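A direct plan would close ring C last, by a carbonylative alkyne annulation.
3,4,5-Trimethoxyphenol A1 would be iodinated to 2-iodo-3,4,5-trimethoxyphenol A2; part of A2 would be benzylated to 1-(benzyloxy)-2-iodo-3,4,5-trimethoxybenzene A3 and ethynylated to 1-(benzyloxy)-2-ethynyl-3,4,5-trimethoxybenzene A4.
A2, A4 and CO would be joined with PdCl2(dppf) and Et2NH to 6'-benzyloxy-5,6,7,2',3',4'-hexamethoxyflavone A5, from which BCl3 would remove the benzyl and the 5-O-methyl group.
Weakest would be the carbonylative annulation: the iodide is flanked by two oxygen substituents and carries a free phenol, so pressurised CO, direct alkynylation, amide formation with Et2NH and 5-exo closure to an aurone would all have to be held in check at once.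
Second would be the benzyl ether, put on and taken off again: two operations that add no complexity and force the last step to do two cleavages together.
Third would be iodination, alkynylation and desilylation: three operations that only prepare the coupling sites.

The route would cut the C2–C1' bond and functionalise neither carbon beforehand. Ring B is 3,4,5-trimethoxyphenol itself: its only C–H positions (2 and 6 of the phenol, equivalent) lie ortho to OH and ortho/para to OMe. The peri pair 5-OH/C4=O of rings A and C would clamp one tBu2Si group, turning 5-hydroxy-6,7-dimethoxychromone into a benzopyrylium ion electrophilic only at C2. Friedel–Crafts addition and hydride abstraction in one flask would join the halves and deliver both free hydroxyls of the target. No CO annulation, no protecting-group step and no halide or alkyne would be needed; ring C would be closed before ring B arrives, and both halves would come from one phenol.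

Key step: step 4

Remark: flavone numbering is used for the chromone core (O1, C2–C4, C4a, C5–C8, C8a) and primed numbers for ring B. The silicon bridge of step 4 is put on and removed within one flask and is treated as activation, not as a protecting-group step.

Step 1
Reactants: 1 3,4,5-trimethoxyphenol
Product: 2 1-(2-hydroxy-4,5,6-trimethoxyphenyl)ethan-1-one
Conditions: AcOH, BF3·OEt2 (3 equiv), 90 °C; then H2O
Reagents that add atoms: acetic acid, CC(=O)O
Why: Friedel–Crafts C-acetylation of a strongly activated phenol (possibly by way of the aryl acetate and a Fries shift); the two free ring positions are equivalent, so only one ketone can form, and the product, held as its O,O-difluoroboron chelate until work-up, is deactivated toward a second acylation; no stereocentre is formed.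

Step 2
Reactants: 2 1-(2-hydroxy-4,5,6-trimethoxyphenyl)ethan-1-one
Product: 4 5,6,7-trimethoxy-4H-chromen-4-one, via enaminone 3 (not isolated)
Conditions: Me2NCH(OMe)2, toluene, 100 °C; evaporate; then conc. HCl, CH2Cl2, 40 °C
Reagents that add atoms: N,N-dimethylformamide dimethyl acetal, COC(OC)N(C)C
Why: Condensation of the methyl ketone with the amide acetal should give the E-enaminone 3, and acid then promotes 6-endo conjugate addition of the ortho phenol with loss of dimethylamine (addition–elimination), the standard enaminone synthesis of 2,3-unsubstituted chromones, which closes ring C before ring B is present; no stereocentre is formed.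

Step 3
Reactants: 4 5,6,7-trimethoxy-4H-chromen-4-one
Product: 5 5-hydroxy-6,7-dimethoxy-4H-chromen-4-one
Conditions: BCl3 (1.5 equiv), CH2Cl2, −78 → 0 °C; then MeOH, H2O
Reagents that add atoms: none
Why: Chelation-directed Lewis-acid cleavage of an aryl methyl ether: boron bound to the C4 carbonyl oxygen can reach only the peri 5-methoxy oxygen, chloride removes that methyl group by SN2 to give the six-membered dichloroboron chelate, and the 6- and 7-methoxy groups, which cannot chelate, should stay; no stereocentre is involved.

Step 4
Reactants: 5 5-hydroxy-6,7-dimethoxy-4H-chromen-4-one; 1 3,4,5-trimethoxyphenol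
Product: 9 5,6'-dihydroxy-6,7,2',3',4'-pentamethoxyflavone, via silylene-bridged benzopyrylium triflate 6 (not isolated), via silylene-bridged 2-aryl-2H-chromene 7 (not isolated), via silylene-bridged flavylium salt 8 (not isolated)
Conditions: tBu2Si(OTf)2 (1.05 equiv), 2,6-di-tert-butyl-4-methylpyridine (2.2 equiv), CH2Cl2, 0 °C → rt; 1 (1.2 equiv), −40 °C → rt; DDQ (1.2 equiv), 0 °C; then HF·pyridine, THF, 0 °C
Reagents that add atoms: none
Why: Proposed new method: a formal cross-dehydrogenative C2–H/aryl C–H coupling run as polar steps, in which tBu2Si(OTf)2 silylates the 5-OH and its second Si–OTf bond is displaced by the peri C4=O so that 5 becomes the O4,O5-silylene-bridged 1-benzopyrylium triflate 6, the free ring carbon of phenol 1 adds to C2 in a Friedel–Crafts step with loss of the proton to the pyridine base to give 2H-chromene 7, DDQ abstracts the C2 hydride (alpha to O1, benzylic, vinylogous to the enol silyl ether) to give flavylium salt 8, and fluoride removes the silylene to uncover C4=O and 5-OH. The closest known reaction types are the C2 addition of carbon nucleophiles to 4-silyloxy-1-benzopyrylium triflates made from chromones and silyl triflates, the C-arylation of flavylium salts by phloroglucinol-type phenols, and the DDQ dehydrogenation of 2H-chromenes and of flavanone silyl enol ethers. No ring of the target is closed here, since ring C is already present; the only ring formed is the temporary six-membered O4–Si–O5 chelate, closed by intramolecular O-silylation and opened again by fluoride. The C2 stereocentre of 7 is formed as a racemate and is erased by the oxidation, so no stereocontrol is needed. The step needs attack at C2 and not C4 of the cation, which the oxygen substituent at C4 secures; a single site on the nucleophile, which phenol 1 secures because its two C–H positions are equivalent; and C- over O-arylation, which follows because O-attack gives a reversible acetal while C-attack is fixed by proton loss and then by oxidation. The hindered silicon, held by two oxygens of one molecule, should not pass to the external phenol, and a small excess of 1 should hold back double arylation.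

Compound list
1 | 3,4,5-trimethoxyphenol | COc1cc(O)cc(OC)c1OC | starting material
2 | 1-(2-hydroxy-4,5,6-trimethoxyphenyl)ethan-1-one | CC(=O)c1c(O)cc(OC)c(OC)c1OC | intermediate
3 | (E)-3-(dimethylamino)-1-(2-hydroxy-4,5,6-trimethoxyphenyl)prop-2-en-1-one (formed in the flask) | CN(C)/C=C/C(=O)c1c(O)cc(OC)c(OC)c1OC | intermediate
4 | 5,6,7-trimethoxy-4H-chromen-4-one | COc1cc2occc(=O)c2c(OC)c1OC | intermediate
5 | 5-hydroxy-6,7-dimethoxy-4H-chromen-4-one | COc1cc2occc(=O)c2c(O)c1OC | intermediate
6 | 6,7-dimethoxy-1-benzopyrylium triflate whose 4-O and 5-O atoms are bridged by one di-tert-butylsilanediyl group (formed in the flask) | COc1cc2[o+]ccc3c2c(O[Si](C(C)(C)C)(C(C)(C)C)O3)c1OC.[O-]S(=O)(=O)C(F)(F)F | intermediate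
7 | racemic 2-(2-hydroxy-4,5,6-trimethoxyphenyl)-6,7-dimethoxy-2H-chromene with the same O4–Si(tBu)2–O5 bridge (formed in the flask) | COc1cc2OC(c3c(O)cc(OC)c(OC)c3OC)C=C4O[Si](C(C)(C)C)(C(C)(C)C)Oc(c1OC)c24 | intermediate
8 | 2-(2-hydroxy-4,5,6-trimethoxyphenyl)-6,7-dimethoxy-1-benzopyrylium with the same O4–Si(tBu)2–O5 bridge, as its 2,3-dichloro-5,6-dicyano-4-hydroxyphenolate (formed in the flask) | COc1cc2[o+]c(-c3c(O)cc(OC)c(OC)c3OC)cc4c2c(O[Si](C(C)(C)C)(C(C)(C)C)O4)c1OC.[O-]c1c(Cl)c(Cl)c(O)c(C#N)c1C#N | intermediate
9 | 5,6'-dihydroxy-6,7,2',3',4'-pentamethoxyflavone (achiral) | COc1cc(O)c(-c2cc(=O)c3c(O)c(OC)c(OC)cc3o2)c(OC)c1OC | target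

Total step count: 4. Longest linear sequence: 4 steps (1 → 2 → 4 → 5 → 9); phenol 1 enters a second time in step 4.

Steps most likely to fail

Step 4. The Friedel–Crafts addition may stall because the benzopyrylium ion, stabilised by four oxygen substituents, is a weak electrophile. Alternatively, DDQ may oxidise the electron-rich phenol ring faster than it takes the C2 hydride. The fallback uses known chemistry, sets out from 2 and comes back at 9. Phenol 1 would be ortho-formylated (MgCl2, Et3N, paraformaldehyde, MeCN, reflux) to 2-hydroxy-4,5,6-trimethoxybenzaldehyde F1 and O-alkylated (2-bromopropane, K2CO3, DMF) to 2-isopropoxy-4,5,6-trimethoxybenzaldehyde F2. Claisen–Schmidt condensation of 2 with F2 (KOH, EtOH) would give (E)-1-(2-hydroxy-4,5,6-trimethoxyphenyl)-3-(2-isopropoxy-4,5,6-trimethoxyphenyl)prop-2-en-1-one F3. Catalytic I2 in DMSO at 130 °C would close and dehydrogenate it to 6'-isopropoxy-5,6,7,2',3',4'-hexamethoxyflavone F4. BCl3 in CH2Cl2 would then cleave the isopropyl ether and the 5-methyl ether to give 9.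

Step 3. The boron chelate at O5 may also activate the neighbouring 6-methoxy group (over-cleavage), or chloride may open the pyranone ring. The fallback sets out from 4 and comes back at 9, keeping the methyl ether through the coupling and cleaving it last. 4 would be activated with TBSOTf and the same pyridine base as 4-(tert-butyldimethylsilyloxy)-5,6,7-trimethoxy-1-benzopyrylium triflate F5. Phenol 1 would add at C2 to give racemic tert-butyl{[2-(2-hydroxy-4,5,6-trimethoxyphenyl)-5,6,7-trimethoxy-2H-chromen-4-yl]oxy}dimethylsilane F6. DDQ and aqueous work-up would give 6'-hydroxy-5,6,7,2',3',4'-hexamethoxyflavone F7. BCl3 would then cleave only the 5-methyl ether, a cleavage that is well established on 5-methoxyflavones. This fallback relies on the coupling of step 4 working; if that fails, the fallback of step 4 applies and 5 is not needed.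

Step 2. Condensation at the acetyl group, which is flanked by OH and OMe and hydrogen-bonded, may be slow, and O-methylation of the phenol by the amide acetal may compete. The fallback sets out from 2 and comes back at 4. Claisen condensation with ethyl formate (NaH, THF) would give racemic 2-hydroxy-5,6,7-trimethoxychroman-4-one F8, the cyclic hemiacetal of the beta-keto aldehyde, which HCl in AcOH would dehydrate to 4.

Further compounds
F1 | step 4 | 2-hydroxy-4,5,6-trimethoxybenzaldehyde | COc1cc(O)c(C=O)c(OC)c1OC
F2 | step 4 | 2-isopropoxy-4,5,6-trimethoxybenzaldehyde | COc1cc(OC(C)C)c(C=O)c(OC)c1OC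
F3 | step 4 | (E)-1-(2-hydroxy-4,5,6-trimethoxyphenyl)-3-(2-isopropoxy-4,5,6-trimethoxyphenyl)prop-2-en-1-one | COc1cc(OC(C)C)c(/C=C/C(=O)c2c(O)cc(OC)c(OC)c2OC)c(OC)c1OC
F4 | step 4 | 6'-isopropoxy-5,6,7,2',3',4'-hexamethoxyflavone | COc1cc(OC(C)C)c(-c2cc(=O)c3c(OC)c(OC)c(OC)cc3o2)c(OC)c1OC
F5 | step 3 | 4-(tert-butyldimethylsilyloxy)-5,6,7-trimethoxy-1-benzopyrylium triflate | COc1cc2[o+]ccc(O[Si](C)(C)C(C)(C)C)c2c(OC)c1OC.[O-]S(=O)(=O)C(F)(F)F
F6 | step 3 | racemic tert-butyl{[2-(2-hydroxy-4,5,6-trimethoxyphenyl)-5,6,7-trimethoxy-2H-chromen-4-yl]oxy}dimethylsilane | COc1cc2OC(c3c(O)cc(OC)c(OC)c3OC)C=C(O[Si](C)(C)C(C)(C)C)c2c(OC)c1OC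
F7 | step 3 | 6'-hydroxy-5,6,7,2',3',4'-hexamethoxyflavone | COc1cc(O)c(-c2cc(=O)c3c(OC)c(OC)c(OC)cc3o2)c(OC)c1OC
F8 | step 2 | racemic 2-hydroxy-5,6,7-trimethoxychroman-4-one | COc1cc2OC(O)CC(=O)c2c(OC)c1OC
A1 | direct plan | 3,4,5-trimethoxyphenol | COc1cc(O)cc(OC)c1OC
A2 | direct plan | 2-iodo-3,4,5-trimethoxyphenol | COc1cc(O)c(I)c(OC)c1OC
A3 | direct plan | 1-(benzyloxy)-2-iodo-3,4,5-trimethoxybenzene | COc1cc(OCc2ccccc2)c(I)c(OC)c1OC
A4 | direct plan | 1-(benzyloxy)-2-ethynyl-3,4,5-trimethoxybenzene | COc1cc(OCc2ccccc2)c(C#C)c(OC)c1OC
A5 | direct plan | 6'-benzyloxy-5,6,7,2',3',4'-hexamethoxyflavone | COc1cc(OCc2ccccc2)c(-c2cc(=O)c3c(OC)c(OC)c(OC)cc3o2)c(OC)c1OC
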